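**Retrosynthetic overview**
1. The target comes from its C3 silyl ether, which is the product of an allylsilane-terminated epoxide-opening oxa/carbacyclization of an acyclic diepoxy Z-allylsilane side chain. This closes the hydroxy-oxepane (ring A) and the methylenecyclohexane (ring B) last, in one flask.
2. The allylsilane is unveiled only at that point, by Negishi coupling of a Z-vinyl bromide that survives Shi epoxidation of the two neighbouring olefins. The axial tertiary acetate comes from equatorial MeLi addition to the ring ketone and acetylation in the same flask.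
3. The acetoxy-oxepane/cyclohexanone half (rings C and D) comes from an enol-silane-terminated epoxide-opening cascade run on the full-length chain. The regiodefined enol silane comes from 1,4-hydrosilylation of an enone.
4. The enone comes from cross-metathesis of a bromo-tetraene (geranylacetone, then alkyne, then Pd bromoallylation) with a diepoxy vinyl ketone (geranyl bromide, then Weinreb amide, Shi epoxidation, vinyl Grignard).
5. Ring order: C and D together (step 8), then A and B together (step 12). Two preformed bicyclic halves are never coupled.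

Assumption and numbering: (E)-geranylacetone and geranyl bromide are bought as single E isomers; C1–C24 label the main chain of the target from the hydroxy-oxepane end (C2 gem-dimethyl carbon, C3 carbinol, C6/C7 ring fusion, C10 methylene-bearing carbon, C11–C14 the CH–CH2–CH2–CH bridge, C15 tertiary acetate carbon, C18/C19 ring fusion, C22 secondary acetate carbon, C23 gem-dimethyl carbon).

**Route**

Step 1
Reactants: 1 (5E)-6,10-dimethylundeca-5,9-dien-2-one [(E)-geranylacetone]
Product: 3 (5E)-6,10-dimethylundeca-5,9-dien-1-yne, via enol phosphate 2 (not isolated)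
Conditions: LiN(iPr)2 (1.05 equiv), THF, −78 °C; ClP(O)(OEt)2, −78 → 23 °C; then LiN(iPr)2 (2.3 equiv), −78 → 23 °C; aq. NH4Cl
Reagents that add atoms: none
Why: Kinetic enolate O-phosphorylation followed by base-induced elimination of diethyl phosphate (Negishi enol phosphate route from methyl ketones to terminal alkynes) gives the alkyne; the E olefin is untouched and no stereocentre is formed.

Step 2
Reactants: 3 (5E)-6,10-dimethylundeca-5,9-dien-1-yne
Product: 4 (4Z,8E)-5-bromo-9,13-dimethyltetradeca-1,4,8,12-tetraene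
Conditions: PdBr2(PhCN)2 (2 mol%), allyl bromide (10 equiv, neat), 23 °C
Reagents that add atoms: allyl bromide, C=CCBr
Why: Pd-catalysed bromoallylation (haloallylation) of a terminal alkyne: syn-bromopalladation by divalent palladium puts Br on the internal carbon, and insertion of allyl bromide with β-bromide elimination delivers the allyl group cis to Br, which fixes the Z geometry that later sets C11 and gives a vinyl bromide inert to dioxirane (a masked allylsilane).

Step 3
Reactants: 5 (2E)-1-bromo-3,7-dimethylocta-2,6-diene (geranyl bromide); 6 N-methoxy-N-methylacetamide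
Product: 7 (4E)-N-methoxy-N,5,9-trimethyldeca-4,8-dienamide
Conditions: 6, LiN(iPr)2, THF, −78 °C; then 5, −78 → 0 °C
Reagents that add atoms: none
Why: Enolate alkylation (SN2) of the lithium enolate of the Weinreb acetamide with the primary allylic bromide gives the chain-extended amide with the E olefin intact.

Step 4
Reactants: 7 (4E)-N-methoxy-N,5,9-trimethyldeca-4,8-dienamide
Product: 8 3-[(2R,3R)-3-{2-[(2R)-3,3-dimethyloxiran-2-yl]ethyl}-3-methyloxiran-2-yl]-N-methoxy-N-methylpropanamide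
Conditions: D-fructose-derived Shi ketone (1,2:4,5-di-O-isopropylidene-β-D-erythro-2,3-hexodiulo-2,6-pyranose, 0.6 equiv), KHSO5 (as 2KHSO5·KHSO4·K2SO4), K2CO3, Bu4NHSO4 (cat.), MeCN/CH2(OMe)2/aq. Na2B4O7 buffer, pH 10.5, 0 °C
Reagents that add atoms: potassium peroxymonosulfate (KHSO5), [K+].[O-]S(=O)(=O)OO
Why: Shi asymmetric epoxidation: the dioxirane of the D-fructose-derived ketone oxidises both electron-rich trisubstituted olefins through the spiro transition state on the same face, which sets the (R,R)-internal and (R)-terminal epoxides (future C18, C19 and C22) under reagent control.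

Step 5
Reactants: 8 the diepoxy Weinreb amide
Product: 9 5-[(2R,3R)-3-{2-[(2R)-3,3-dimethyloxiran-2-yl]ethyl}-3-methyloxiran-2-yl]pent-1-en-3-one
Conditions: CH2=CHMgBr (1.5 equiv), THF, −78 → 0 °C; inverse quench into cold aq. NH4Cl
Reagents that add atoms: vinylmagnesium bromide, C=C[Mg]Br
Why: Weinreb ketone synthesis: the magnesium-chelated tetrahedral adduct stops at mono-addition and collapses only on the cold quench, so the vinyl ketone forms without attack on the trisubstituted epoxides.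

Step 6
Reactants: 4 (4Z,8E)-5-bromo-9,13-dimethyltetradeca-1,4,8,12-tetraene (2 equiv); 9 the diepoxy vinyl ketone
Product: 10 (4E,7Z,11E)-8-bromo-1-[(2R,3R)-3-{2-[(2R)-3,3-dimethyloxiran-2-yl]ethyl}-3-methyloxiran-2-yl]-12,16-dimethylheptadeca-4,7,11,15-tetraen-3-one
Conditions: second-generation Hoveyda–Grubbs catalyst (5 mol%), 1,4-benzoquinone (10 mol%), CH2Cl2, 40 °C
Reagents that add atoms: none
Why: Olefin cross-metathesis joins the only monosubstituted olefin of 4 to the vinyl ketone with loss of ethene and gives the E enone under thermodynamic control, because the trisubstituted olefins, the vinyl bromide and the epoxides do not engage the ruthenium carbene.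

Step 7
Reactants: 10 the bromo diepoxy enone
Product: 11 {[(3Z,7Z,11E)-8-bromo-1-[(2R,3R)-3-{2-[(2R)-3,3-dimethyloxiran-2-yl]ethyl}-3-methyloxiran-2-yl]-12,16-dimethylheptadeca-3,7,11,15-tetraen-3-yl]oxy}triethylsilane
Conditions: Et3SiH (1.5 equiv), RhCl(PPh3)3 (2 mol%), benzene, 50 °C; filtration through Et3N-deactivated silica
Reagents that add atoms: triethylsilane, CC[SiH](CC)CC
Why: Rhodium-catalysed 1,4-hydrosilylation of the enone (hydride to C13, silicon to oxygen) gives the C14=C15 silyl enol ether regiospecifically, mainly as the Z isomer from the s-cis enone, a regiochemistry that enolisation of the saturated ketone could not deliver.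

Step 8
Reactants: 11 the triethylsilyl enol ether
Product: 13 (3R,5aR,6R,9aR)-6-[(3Z,7E)-4-bromo-8,12-dimethyltrideca-3,7,11-trien-1-yl]-3-hydroxy-2,2,5a-trimethyloctahydro-1-benzoxepin-7(2H)-one, via bicyclic trimethylsilyl ether 12 (not isolated)
Conditions: Me3SiOTf (1.2 equiv), 2,6-di-tert-butyl-4-methylpyridine (2 equiv), CH2Cl2, −78 °C; then K2CO3, MeOH, 23 °C
Reagents that add atoms: none
Why: Lewis-acid-triggered epoxide-opening oxa/carbacyclization cascade with Mukaiyama-type termination: the O-silylated terminal epoxide is opened at its tertiary carbon by the oxygen of the neighbouring epoxide (oxepane), and the resulting epoxonium ion is opened at its tertiary carbon with inversion by the enol silane through a chair transition state, so the epoxide configurations are relayed into the trans ring fusion (C18, C19) and C22 while C14 takes the equatorial side chain, which is also the thermodynamic outcome of the K2CO3/MeOH treatment that removes the silyl ether.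

Step 9
Reactants: 13 the bicyclic keto alcohol
Product: 15 (3R,5aR,6R,7S,9aR)-6-[(3Z,7E)-4-bromo-8,12-dimethyltrideca-3,7,11-trien-1-yl]-2,2,5a,7-tetramethyldecahydro-1-benzoxepine-3,7-diyl diacetate, via dilithium dialkoxide 14 (not isolated)
Conditions: MeLi (3.5 equiv), THF, −78 °C; then Ac2O (10 equiv), 4-(dimethylamino)pyridine (cat.), −78 → 23 °C
Reagents that add atoms: methyllithium, [Li]C; acetic anhydride, CC(=O)OC(C)=O
Why: 1,2-Addition of MeLi to the ring ketone comes from the equatorial direction because the axial angular methyl group on C19 blocks the axial trajectory, which gives the axial tertiary alkoxide (C15, S), and both lithium alkoxides are then acetylated in the flask by Ac2O (alkoxide trapping), the vinyl bromide being inert to MeLi at −78 °C.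

Step 10
Reactants: 15 the bromo-triene diacetate
Product: 16 (3R,5aR,6R,7S,9aR)-6-{(3Z)-4-bromo-6-[(2R,3R)-3-{2-[(2R)-3,3-dimethyloxiran-2-yl]ethyl}-3-methyloxiran-2-yl]hex-3-en-1-yl}-2,2,5a,7-tetramethyldecahydro-1-benzoxepine-3,7-diyl diacetate
Conditions: D-fructose-derived Shi ketone (0.6 equiv), KHSO5 (as 2KHSO5·KHSO4·K2SO4), K2CO3, Bu4NHSO4 (cat.), MeCN/CH2(OMe)2/aq. Na2B4O7 buffer, pH 10.5, 0 °C
Reagents that add atoms: potassium peroxymonosulfate (KHSO5), [K+].[O-]S(=O)(=O)OO
Why: Second Shi asymmetric epoxidation: the two remaining trisubstituted olefins are oxidised on the same face by the chiral dioxirane to give the (R)-terminal and (R,R)-internal epoxides (future C3, C6 and C7), while the electron-poor vinyl bromide is inert to the electrophilic oxidant and the acetates survive pH 10.5 at 0 °C.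

Step 11
Reactants: 16 the diepoxy vinyl bromide diacetate
Product: 17 (3R,5aR,6R,7S,9aR)-6-{(3Z)-6-[(2R,3R)-3-{2-[(2R)-3,3-dimethyloxiran-2-yl]ethyl}-3-methyloxiran-2-yl]-4-[(trimethylsilyl)methyl]hex-3-en-1-yl}-2,2,5a,7-tetramethyldecahydro-1-benzoxepine-3,7-diyl diacetate
Conditions: Me3SiCH2MgCl (3 equiv), ZnCl2 (3.3 equiv), THF, 0 °C; then 16, Pd(PPh3)4 (5 mol%), 50 °C
Reagents that add atoms: (trimethylsilyl)methylmagnesium chloride, C[Si](C)(C)C[Mg]Cl
Why: Negishi cross-coupling of the alkenyl bromide with the (trimethylsilyl)methylzinc reagent under zerovalent palladium catalysis proceeds with retention of olefin geometry and unveils the Z-allylsilane; the organozinc has no β-hydrogen and tolerates acetates and epoxides.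

Step 12
Reactants: 17 the diepoxy allylsilane diacetate
Product: 19 (3R,5aR,6R,7S,9aR)-6-{2-[(3R,5aR,6S,9aR)-3-hydroxy-2,2,5a-trimethyl-7-methylidenedecahydro-1-benzoxepin-6-yl]ethyl}-2,2,5a,7-tetramethyldecahydro-1-benzoxepine-3,7-diyl diacetate (target), via tetracyclic trimethylsilyl ether 18 (not isolated)
Conditions: Me3SiOTf (0.3 equiv), 2,6-di-tert-butyl-4-methylpyridine (0.5 equiv), CH2Cl2, −78 → −40 °C; then citric acid, MeOH, 23 °C
Reagents that add atoms: none
Why: Second epoxide-opening oxa/carbacyclization cascade, now with Sakurai-type (SE2′) termination: the silylated terminal epoxide is opened by the neighbouring epoxide oxygen, the epoxonium ion is attacked with inversion at C6 by C11 of the Z-allylsilane through a chair transition state (C6, C7 and C11 set, side chain equatorial), loss of silicon from the β-silyl cation gives only the exocyclic methylene and returns Me3SiOTf, and mild acidic methanolysis frees the C3 hydroxyl without touching the acetates.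

**Compound list**
1 | (5E)-6,10-dimethylundeca-5,9-dien-2-one, (E)-geranylacetone | CC(=O)CC/C=C(\C)CCC=C(C)C | starting material
2 | diethyl (5E)-6,10-dimethylundeca-1,5,9-trien-2-yl phosphate | C=C(CC/C=C(\C)CCC=C(C)C)OP(=O)(OCC)OCC | intermediate
3 | (5E)-6,10-dimethylundeca-5,9-dien-1-yne | C#CCC/C=C(\C)CCC=C(C)C | intermediate
4 | (4Z,8E)-5-bromo-9,13-dimethyltetradeca-1,4,8,12-tetraene | C=CC/C=C(\Br)CC/C=C(\C)CCC=C(C)C | intermediate
5 | (2E)-1-bromo-3,7-dimethylocta-2,6-diene, geranyl bromide | BrC/C=C(\C)CCC=C(C)C | starting material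
6 | N-methoxy-N-methylacetamide | CC(=O)N(C)OC | starting material
7 | (4E)-N-methoxy-N,5,9-trimethyldeca-4,8-dienamide | CON(C)C(=O)CC/C=C(\C)CCC=C(C)C | intermediate
8 | 3-[(2R,3R)-3-{2-[(2R)-3,3-dimethyloxiran-2-yl]ethyl}-3-methyloxiran-2-yl]-N-methoxy-N-methylpropanamide | CON(C)C(=O)CC[C@H]1O[C@]1(C)CC[C@H]1OC1(C)C | intermediate
9 | 5-[(2R,3R)-3-{2-[(2R)-3,3-dimethyloxiran-2-yl]ethyl}-3-methyloxiran-2-yl]pent-1-en-3-one | C=CC(=O)CC[C@H]1O[C@]1(C)CC[C@H]1OC1(C)C | intermediate
10 | (4E,7Z,11E)-8-bromo-1-[(2R,3R)-3-{2-[(2R)-3,3-dimethyloxiran-2-yl]ethyl}-3-methyloxiran-2-yl]-12,16-dimethylheptadeca-4,7,11,15-tetraen-3-one | CC(C)=CCC/C(C)=C/CC/C(Br)=C/C/C=C/C(=O)CC[C@H]1O[C@]1(C)CC[C@H]1OC1(C)C | intermediate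
11 | {[(3Z,7Z,11E)-8-bromo-1-[(2R,3R)-3-{2-[(2R)-3,3-dimethyloxiran-2-yl]ethyl}-3-methyloxiran-2-yl]-12,16-dimethylheptadeca-3,7,11,15-tetraen-3-yl]oxy}triethylsilane | CC(C)=CCC/C(C)=C/CC/C(Br)=C/CC/C=C(O[Si](CC)(CC)CC)/CC[C@H]1O[C@]1(C)CC[C@H]1OC1(C)C | intermediate
12 | (3R,5aR,6R,9aR)-6-[(3Z,7E)-4-bromo-8,12-dimethyltrideca-3,7,11-trien-1-yl]-2,2,5a-trimethyl-3-[(trimethylsilyl)oxy]octahydro-1-benzoxepin-7(2H)-one | CC(C)=CCC/C(C)=C/CC/C(Br)=C/CC[C@@H]1[C@@]2(C)CC[C@@H](O[Si](C)(C)C)C(C)(C)O[C@@H]2CCC1=O | intermediate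
13 | (3R,5aR,6R,9aR)-6-[(3Z,7E)-4-bromo-8,12-dimethyltrideca-3,7,11-trien-1-yl]-3-hydroxy-2,2,5a-trimethyloctahydro-1-benzoxepin-7(2H)-one | CC(C)=CCC/C(C)=C/CC/C(Br)=C/CC[C@@H]1[C@@]2(C)CC[C@@H](O)C(C)(C)O[C@@H]2CCC1=O | intermediate
14 | dilithium (3R,5aR,6R,7S,9aR)-6-[(3Z,7E)-4-bromo-8,12-dimethyltrideca-3,7,11-trien-1-yl]-2,2,5a,7-tetramethyldecahydro-1-benzoxepine-3,7-diolate | [Li+].[Li+].CC(C)=CCC/C(C)=C/CC/C(Br)=C/CC[C@@H]1[C@@]2(C)CC[C@@H]([O-])C(C)(C)O[C@@H]2CC[C@]1(C)[O-] | intermediate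
15 | (3R,5aR,6R,7S,9aR)-6-[(3Z,7E)-4-bromo-8,12-dimethyltrideca-3,7,11-trien-1-yl]-2,2,5a,7-tetramethyldecahydro-1-benzoxepine-3,7-diyl diacetate | CC(C)=CCC/C(C)=C/CC/C(Br)=C/CC[C@@H]1[C@@]2(C)CC[C@@H](OC(C)=O)C(C)(C)O[C@@H]2CC[C@]1(C)OC(C)=O | intermediate
16 | (3R,5aR,6R,7S,9aR)-6-{(3Z)-4-bromo-6-[(2R,3R)-3-{2-[(2R)-3,3-dimethyloxiran-2-yl]ethyl}-3-methyloxiran-2-yl]hex-3-en-1-yl}-2,2,5a,7-tetramethyldecahydro-1-benzoxepine-3,7-diyl diacetate | CC1(C)O[C@@H]1CC[C@@]1(C)O[C@@H]1CC/C(Br)=C/CC[C@@H]1[C@@]2(C)CC[C@@H](OC(C)=O)C(C)(C)O[C@@H]2CC[C@]1(C)OC(C)=O | intermediate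
17 | (3R,5aR,6R,7S,9aR)-6-{(3Z)-6-[(2R,3R)-3-{2-[(2R)-3,3-dimethyloxiran-2-yl]ethyl}-3-methyloxiran-2-yl]-4-[(trimethylsilyl)methyl]hex-3-en-1-yl}-2,2,5a,7-tetramethyldecahydro-1-benzoxepine-3,7-diyl diacetate | CC1(C)O[C@@H]1CC[C@@]1(C)O[C@@H]1CC/C(C[Si](C)(C)C)=C/CC[C@@H]1[C@@]2(C)CC[C@@H](OC(C)=O)C(C)(C)O[C@@H]2CC[C@]1(C)OC(C)=O | intermediate
18 | (3R,5aR,6R,7S,9aR)-2,2,5a,7-tetramethyl-6-{2-[(3R,5aR,6S,9aR)-2,2,5a-trimethyl-7-methylidene-3-[(trimethylsilyl)oxy]decahydro-1-benzoxepin-6-yl]ethyl}decahydro-1-benzoxepine-3,7-diyl diacetate | C=C1CC[C@H]2OC(C)(C)[C@H](O[Si](C)(C)C)CC[C@]2(C)[C@H]1CC[C@@H]1[C@@]2(C)CC[C@@H](OC(C)=O)C(C)(C)O[C@@H]2CC[C@]1(C)OC(C)=O | intermediate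
19 | (3R,5aR,6R,7S,9aR)-6-{2-[(3R,5aR,6S,9aR)-3-hydroxy-2,2,5a-trimethyl-7-methylidenedecahydro-1-benzoxepin-6-yl]ethyl}-2,2,5a,7-tetramethyldecahydro-1-benzoxepine-3,7-diyl diacetate (CNP0412606.2) | C=C1CC[C@H]2OC(C)(C)[C@H](O)CC[C@]2(C)[C@H]1CC[C@@H]1[C@@]2(C)CC[C@@H](OC(C)=O)C(C)(C)O[C@@H]2CC[C@]1(C)OC(C)=O | target

**Totals**
Total step count: 12.
Longest linear sequence: 10 steps (steps 3 to 12, from geranyl bromide).

**Three steps most likely to fail, each with a fallback**

Step 8 (first cascade). A trisubstituted enol silane has to out-compete hydride shift and tetrahydrofuran/tetrahydropyran pathways while two epoxides are activated at once. Fallback: build the two rings one after the other, setting out from 11 and coming back at 13. Compound 11 is treated with only 10 mol% Et3SiOTf (2,6-di-tert-butyl-4-methylpyridine, CH2Cl2, −78 °C), so that the fast six-membered Mukaiyama-type opening of the internal epoxide with silyl transfer gives the monocyclic triethylsilyloxy ketone F1 with the terminal epoxide intact. Bu4NF/AcOH (THF, 0 °C) then gives the hydroxy epoxide F2. A separate acid-mediated 7-endo hydroxy-epoxide cyclization at the tertiary epoxide carbon (camphorsulfonic acid, CH2Cl2, 0 °C) closes the oxepane and gives 13.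

Step 11 (Negishi coupling). A hindered trisubstituted alkenyl bromide must couple while two acid-sensitive epoxides sit next to Lewis-acidic zinc halides. Fallback: reverse the polarity of the coupling, setting out from 16 and coming back at 17. Miyaura borylation of 16 (bis(pinacolato)diboron, PdCl2(dppf), KOAc, dioxane, 80 °C) gives the alkenyl pinacol boronate F3 with retention of geometry. Suzuki–Miyaura coupling of F3 with (iodomethyl)trimethylsilane (Pd(OAc)2, 2-dicyclohexylphosphino-2′,6′-dimethoxybiphenyl, K3PO4, THF/H2O, 50 °C) gives 17 with no zinc halide present.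

Step 12 (second cascade). The axial tertiary acetate may ionise or eliminate under silyl triflate. Fallback: change the order so that the last cascade is run on the ketone and the tertiary acetate is installed afterwards, setting out from 13 and coming back at 18.
- 13 is acetylated only at the secondary hydroxyl (Ac2O, pyridine, 23 °C) to give the keto acetate F4.
- Shi epoxidation as in step 10 gives the diepoxide F5.
- Negishi coupling as in step 11 gives the allylsilane keto acetate F6.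
- The Me3SiOTf cascade of step 12, stopped before methanolysis, gives the tetracyclic keto acetate silyl ether F7.
- Chemoselective addition of MeLi/CeCl3 to the ketone (THF, −78 °C, secondary acetate untouched) followed by Ac2O gives 18, which is desilylated with citric acid/MeOH as in step 12.

**Further compounds**
F1 | step 8 | (2R,3R,4R)-2-[(3Z,7E)-4-bromo-8,12-dimethyltrideca-3,7,11-trien-1-yl]-3-{2-[(2R)-3,3-dimethyloxiran-2-yl]ethyl}-3-methyl-4-[(triethylsilyl)oxy]cyclohexan-1-one | CC(C)=CCC/C(C)=C/CC/C(Br)=C/CC[C@@H]1[C@@](C)(CC[C@H]2OC2(C)C)[C@H](O[Si](CC)(CC)CC)CCC1=O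
F2 | step 8 | (2R,3R,4R)-2-[(3Z,7E)-4-bromo-8,12-dimethyltrideca-3,7,11-trien-1-yl]-3-{2-[(2R)-3,3-dimethyloxiran-2-yl]ethyl}-4-hydroxy-3-methylcyclohexan-1-one | CC(C)=CCC/C(C)=C/CC/C(Br)=C/CC[C@@H]1[C@@](C)(CC[C@H]2OC2(C)C)[C@H](O)CCC1=O
F3 | step 11 | (3R,5aR,6R,7S,9aR)-6-{(3E)-6-[(2R,3R)-3-{2-[(2R)-3,3-dimethyloxiran-2-yl]ethyl}-3-methyloxiran-2-yl]-4-(4,4,5,5-tetramethyl-1,3,2-dioxaborolan-2-yl)hex-3-en-1-yl}-2,2,5a,7-tetramethyldecahydro-1-benzoxepine-3,7-diyl diacetate | CC1(C)O[C@@H]1CC[C@@]1(C)O[C@@H]1CC/C(B2OC(C)(C)C(C)(C)O2)=C/CC[C@@H]1[C@@]2(C)CC[C@@H](OC(C)=O)C(C)(C)O[C@@H]2CC[C@]1(C)OC(C)=O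
F4 | step 12 | (3R,5aR,6R,9aR)-6-[(3Z,7E)-4-bromo-8,12-dimethyltrideca-3,7,11-trien-1-yl]-2,2,5a-trimethyl-7-oxodecahydro-1-benzoxepin-3-yl acetate | CC(C)=CCC/C(C)=C/CC/C(Br)=C/CC[C@@H]1[C@@]2(C)CC[C@@H](OC(C)=O)C(C)(C)O[C@@H]2CCC1=O
F5 | step 12 | (3R,5aR,6R,9aR)-6-{(3Z)-4-bromo-6-[(2R,3R)-3-{2-[(2R)-3,3-dimethyloxiran-2-yl]ethyl}-3-methyloxiran-2-yl]hex-3-en-1-yl}-2,2,5a-trimethyl-7-oxodecahydro-1-benzoxepin-3-yl acetate | CC1(C)O[C@@H]1CC[C@@]1(C)O[C@@H]1CC/C(Br)=C/CC[C@@H]1[C@@]2(C)CC[C@@H](OC(C)=O)C(C)(C)O[C@@H]2CCC1=O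
F6 | step 12 | (3R,5aR,6R,9aR)-6-{(3Z)-6-[(2R,3R)-3-{2-[(2R)-3,3-dimethyloxiran-2-yl]ethyl}-3-methyloxiran-2-yl]-4-[(trimethylsilyl)methyl]hex-3-en-1-yl}-2,2,5a-trimethyl-7-oxodecahydro-1-benzoxepin-3-yl acetate | CC1(C)O[C@@H]1CC[C@@]1(C)O[C@@H]1CC/C(C[Si](C)(C)C)=C/CC[C@@H]1[C@@]2(C)CC[C@@H](OC(C)=O)C(C)(C)O[C@@H]2CCC1=O
F7 | step 12 | (3R,5aR,6R,9aR)-2,2,5a-trimethyl-6-{2-[(3R,5aR,6S,9aR)-2,2,5a-trimethyl-7-methylidene-3-[(trimethylsilyl)oxy]decahydro-1-benzoxepin-6-yl]ethyl}-7-oxodecahydro-1-benzoxepin-3-yl acetate | C=C1CC[C@H]2OC(C)(C)[C@H](O[Si](C)(C)C)CC[C@]2(C)[C@H]1CC[C@@H]1[C@@]2(C)CC[C@@H](OC(C)=O)C(C)(C)O[C@@H]2CCC1=O
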